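**Retrosynthetic overview**

1. Target 27 ⇐ desilylation ⇐ Steglich esterification of the C4 hydroxyl (22) with the TBS-protected (S)-Roche acid 25; the α-methylene-γ-lactone ⇐ Mannich/elimination on trans-lactone 18 ⇐ C3a acetate arm (enolate alkylation) and equatorial C7a–OH (electron-transfer reduction) on cyclohexanone 14.
2. Cyclohexanone 14 (C7 and quaternary C6 set together) ⇐ Claisen ring contraction, 8 → 6, of the 2-alkylidene oxocine 13: the exocyclic enol-ether carbon (C7) bonds across the ring to C6 and the ring O–CH2 bond breaks, so O and CH2 leave the ring and become the C7a carbonyl oxygen and the vinyl terminus.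
3. Enabling feature: in the six-membered carbocycle the oxygen-bearing C7a is 1,3 to the quaternary C6 that carries the vinyl group, so C7a(O)–C7–C6–CH=CH2 is a γ,δ-unsaturated carbonyl unit. Joining the C7a oxygen to the vinyl CH2 as an allylic ether gives an eight-membered ring (O, C7a, C3a, C4, C5, C6, CH=, CH2) that carries the stereodefined C4 oxygen, which steers the contraction.
4. Oxocine 12 ⇐ RCM of allyl vinyl ether 11 ⇐ copper-catalysed O-vinylation of allyl alcohol with (Z)-β-iodo enone 9 ⇐ ynone 8 ⇐ alkyne 6 + Weinreb amide 7; 6 ⇐ (S)-epichlorohydrin, isopropenylmagnesium bromide and lithium acetylide (C4 stereocentre from the chiral pool).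
5. Order of ring formation: oxocine (RCM) → cyclohexane (ring contraction) → γ-lactone.

Key step: step 8

Remark: locants C3, C3a, C4, C5, C6, C7 and C7a are those of the 1-benzofuran-2-one core of the target (C7a lactone C–O carbon, C7 carrying the hydroxypropenyl group, quaternary C6, C5 methylene, C4 carrying the ester, C3a ring fusion) and are used for the same carbons in all earlier compounds; compounds 1, 2, 7, 10, 15 and 23 are taken as commercial.

**Route**

Step 1
Reactants: 1 (2S)-2-(chloromethyl)oxirane [(S)-epichlorohydrin]; 2 isopropenylmagnesium bromide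
Product: 3 (2S)-1-chloro-4-methylpent-4-en-2-ol
Conditions: 2 (1.2 equiv), CuI (10 mol%), THF, −40 to −20 °C; H2O work-up
Reagents that add atoms: none
Why: Copper-catalysed Grignard opening of the terminal epoxide at its CH2 carbon (SN2) leaves the carbinol stereocentre, the future C4, untouched.

Step 2
Reactants: 3 (2S)-1-chloro-4-methylpent-4-en-2-ol
Product: 5 (4S)-6-methylhept-6-en-1-yn-4-ol, via epoxide 4 (not isolated)
Conditions: lithium acetylide–ethylenediamine complex (3 equiv), DMSO, 0 °C to rt; H2O work-up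
Reagents that add atoms: lithium acetylide–ethylenediamine complex, [Li]C#C.NCCN
Why: One equivalent of acetylide deprotonates the chlorohydrin, which closes to the terminal epoxide (intramolecular Williamson reaction), and a further equivalent opens it at CH2 (SN2), again without touching the stereocentre.

Step 3
Reactants: 5 (4S)-6-methylhept-6-en-1-yn-4-ol
Product: 6 1-methoxy-4-({[(4S)-6-methylhept-6-en-1-yn-4-yl]oxy}methyl)benzene
Conditions: NaH, 4-methoxybenzyl chloride, Bu4NI (cat.), THF/DMF, 0 °C to rt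
Reagents that add atoms: 4-methoxybenzyl chloride, COc1ccc(CCl)cc1
Why: Williamson etherification of the alkoxide gives the PMB ether that later steers the ring contraction and is removable in the presence of silyl ethers.

Step 4
Reactants: 6 1-methoxy-4-({[(4S)-6-methylhept-6-en-1-yn-4-yl]oxy}methyl)benzene; 7 2-[(tert-butyldimethylsilyl)oxy]-N-methoxy-N-methylacetamide
Product: 8 (6S)-1-[(tert-butyldimethylsilyl)oxy]-6-[(4-methoxyphenyl)methoxy]-8-methylnon-8-en-3-yn-2-one
Conditions: n-BuLi (1.05 equiv), THF, −78 °C; then 7, −78 to −20 °C; H2O work-up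
Reagents that add atoms: none
Why: Weinreb ketone synthesis: the lithium acetylide acylates once because the chelated tetrahedral intermediate only collapses on work-up.

Step 5
Reactants: 8 (6S)-1-[(tert-butyldimethylsilyl)oxy]-6-[(4-methoxyphenyl)methoxy]-8-methylnon-8-en-3-yn-2-one
Product: 9 (3Z,6S)-1-[(tert-butyldimethylsilyl)oxy]-4-iodo-6-[(4-methoxyphenyl)methoxy]-8-methylnona-3,8-dien-2-one
Conditions: NaI (1.2 equiv), AcOH (3 equiv), acetone, 0 °C to rt, dark
Reagents that add atoms: sodium iodide, [Na+].[I-]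
Why: Conjugate addition of iodide to the ynone and in-plane protonation of the allenolate amount to anti-hydroiodination, which should give the (Z)-β-iodo enone with iodine cis to the acyl group.

Step 6
Reactants: 9 (3Z,6S)-1-[(tert-butyldimethylsilyl)oxy]-4-iodo-6-[(4-methoxyphenyl)methoxy]-8-methylnona-3,8-dien-2-one; 10 prop-2-en-1-ol
Product: 11 (3Z,6S)-1-[(tert-butyldimethylsilyl)oxy]-6-[(4-methoxyphenyl)methoxy]-8-methyl-4-(prop-2-en-1-yloxy)nona-3,8-dien-2-one
Conditions: 10 (3 equiv), CuI (10 mol%), 3,4,7,8-tetramethyl-1,10-phenanthroline (20 mol%), Cs2CO3 (1.5 equiv), toluene, 50 °C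
Reagents that add atoms: none
Why: Copper-catalysed Ullmann-type C–O coupling (O-vinylation) should replace iodide by allyloxy with retention of olefin geometry, keeping the ether oxygen cis to the acyl group, at a temperature well below that of an acyclic Claisen rearrangement.

Step 7
Reactants: 11 (3Z,6S)-1-[(tert-butyldimethylsilyl)oxy]-6-[(4-methoxyphenyl)methoxy]-8-methyl-4-(prop-2-en-1-yloxy)nona-3,8-dien-2-one
Product: 12 (2Z,4S,6Z)-2-{3-[(tert-butyldimethylsilyl)oxy]-2-oxopropylidene}-4-[(4-methoxyphenyl)methoxy]-6-methyl-3,4,5,8-tetrahydro-2H-oxocine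
Conditions: second-generation Grubbs catalyst (10 mol%), 1,4-benzoquinone (20 mol%), CH2Cl2 (1 mM), 40 °C
Reagents that add atoms: none
Why: Ring-closing olefin metathesis joins the allyl ether and the 1,1-disubstituted olefin with loss of ethylene; the eight-membered ring can only hold the (Z)-trisubstituted olefin, and the planar enol ether unit together with high dilution should favour cyclisation over oligomerisation.

Step 8
Reactants: 12 (2Z,4S,6Z)-2-{3-[(tert-butyldimethylsilyl)oxy]-2-oxopropylidene}-4-[(4-methoxyphenyl)methoxy]-6-methyl-3,4,5,8-tetrahydro-2H-oxocine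
Product: 14 (2R,3R,5S)-2-{3-[(tert-butyldimethylsilyl)oxy]prop-1-en-2-yl}-3-ethenyl-5-[(4-methoxyphenyl)methoxy]-3-methylcyclohexan-1-one, via dienyl ether 13 (not isolated)
Conditions: Cp2TiMe2 (2 equiv), toluene, pyridine (1%), 65 °C, dark; filtration through basic alumina; then toluene, K2CO3 (solid), 120 °C
Reagents that add atoms: dimethyltitanocene Cp2TiMe2, C[Ti](C)(C1C=CC=C1)C1C=CC=C1
Why: Cp2TiMe2 transfers CH2 to the vinylogous-ester carbonyl (Petasis methylenation via an oxatitanacyclobutane) to give the 2-alkoxy-1,3-diene 13, whose allyl vinyl ether unit then undergoes a concerted thermal [3,3] sigmatropic shift (aliphatic Claisen rearrangement; closest known type: methylenation–Claisen rearrangement of 2-methylene oxacycles and Claisen ring contraction of cyclic allyl vinyl ethers). The exocyclic enol-ether carbon (future C7) bonds across the ring to the methyl-bearing olefin carbon (future C6) while the ring O–CH2 bond breaks, so the carbocycle is closed by transannular C–C bond formation through a bicyclo[3.3.1]-like chair–chair transition state and the ring shrinks by the two atoms O and CH2, which reappear as the C7a carbonyl oxygen and the vinyl terminus. The quaternary C6 is set because the O–CH2–CH= bridge must span C7a and C6 diaxially on the nascent chair (vinyl axial, methyl equatorial), and the olefin face is chosen by the C4–OPMB group, which must sit exo (equatorial) since the endo position collides with the OCH2 carbon; this should give vinyl trans to OPMB. C7 is set by the (Z)-enol ether geometry fixed in steps 5 and 6: the substituent cis to the ring oxygen ends up equatorial, that is cis to the vinyl group. The step needs methylenation of the only carbonyl, an intact (Z)-enol ether (base-washed glass, no acid) and periselectivity over a [1,5]-hydrogen shift, which the (Z)-geometry excludes because the ring CH2 next to the enol ether carbon is held trans to the diene; relief of medium-ring strain and C=O formation make the contraction irreversible.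

Step 9
Reactants: 14 (2R,3R,5S)-2-{3-[(tert-butyldimethylsilyl)oxy]prop-1-en-2-yl}-3-ethenyl-5-[(4-methoxyphenyl)methoxy]-3-methylcyclohexan-1-one; 15 methyl bromoacetate
Product: 16 methyl 2-[(1R,3R,4R,6S)-3-{3-[(tert-butyldimethylsilyl)oxy]prop-1-en-2-yl}-4-ethenyl-6-[(4-methoxyphenyl)methoxy]-4-methyl-2-oxocyclohexyl]acetate
Conditions: LiN(SiMe3)2 (1.1 equiv), THF, −78 °C; then 15 (1.5 equiv), DMPU, −78 to −40 °C
Reagents that add atoms: none
Why: Kinetic lithium enolate alkylation: the bulky amide should take a proton from the less hindered C3a methylene and not the C7 methine next to the quaternary carbon, and the electrophile should enter trans to the adjacent OPMB group so that the new C3a substituent is equatorial (the centre can also be epimerised to this arrangement).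

Step 10
Reactants: 16 methyl 2-[(1R,3R,4R,6S)-3-{3-[(tert-butyldimethylsilyl)oxy]prop-1-en-2-yl}-4-ethenyl-6-[(4-methoxyphenyl)methoxy]-4-methyl-2-oxocyclohexyl]acetate
Product: 18 (3aR,4S,6R,7R,7aR)-7-{3-[(tert-butyldimethylsilyl)oxy]prop-1-en-2-yl}-6-ethenyl-4-[(4-methoxyphenyl)methoxy]-6-methylhexahydro-1-benzofuran-2(3H)-one, via hydroxy ester 17 (not isolated)
Conditions: SmI2 (2.5 equiv), THF/MeOH (4:1), 0 °C; then PPTS (cat.), toluene, 50 °C
Reagents that add atoms: none
Why: Single-electron (SmI2) ketone reduction should place the samarium-bound oxygen equatorial and so give the equatorial C7a–OH trans to both neighbours (a hydride reagent would be steered to the other face by the axial vinyl group), and the γ-hydroxy ester then lactonises to the trans-fused lactone.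

Step 11
Reactants: 18 (3aR,4S,6R,7R,7aR)-7-{3-[(tert-butyldimethylsilyl)oxy]prop-1-en-2-yl}-6-ethenyl-4-[(4-methoxyphenyl)methoxy]-6-methylhexahydro-1-benzofuran-2(3H)-one
Product: 21 (3aR,4S,6R,7R,7aR)-7-{3-[(tert-butyldimethylsilyl)oxy]prop-1-en-2-yl}-6-ethenyl-4-[(4-methoxyphenyl)methoxy]-6-methyl-3-methylidenehexahydro-1-benzofuran-2(3H)-one, via Mannich base 19 (not isolated), via ammonium iodide 20 (not isolated)
Conditions: LiN(iPr)2 (1.2 equiv), THF, −78 °C; Me2N=CH2+ I− (Eschenmoser's salt), −78 to 0 °C; then MeI, MeOH, rt; then aq. NaHCO3/CH2Cl2, rt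
Reagents that add atoms: N,N-dimethylmethyleneiminium iodide (Eschenmoser's salt), C=[N+](C)C.[I-]
Why: Mannich reaction of the lactone enolate, N-quaternisation and E1cB (Hofmann-type) elimination install the exocyclic methylene; the transient C3 stereocentre is destroyed.

Step 12
Reactants: 21 (3aR,4S,6R,7R,7aR)-7-{3-[(tert-butyldimethylsilyl)oxy]prop-1-en-2-yl}-6-ethenyl-4-[(4-methoxyphenyl)methoxy]-6-methyl-3-methylidenehexahydro-1-benzofuran-2(3H)-one
Product: 22 (3aR,4S,6R,7R,7aR)-7-{3-[(tert-butyldimethylsilyl)oxy]prop-1-en-2-yl}-6-ethenyl-4-hydroxy-6-methyl-3-methylidenehexahydro-1-benzofuran-2(3H)-one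
Conditions: DDQ (1.5 equiv), CH2Cl2/pH 7 buffer (10:1), 0 °C to rt
Reagents that add atoms: none
Why: Oxidative cleavage of the p-methoxybenzyl ether by DDQ (benzylic hydride abstraction, hydrolysis of the oxocarbenium ion) should free only the C4 hydroxyl; silyl ethers, olefins and the α-methylene lactone are inert.

Step 13
Reactants: 23 methyl (2S)-3-hydroxy-2-methylpropanoate [(S)-Roche ester]
Product: 24 methyl (2S)-3-[(tert-butyldimethylsilyl)oxy]-2-methylpropanoate
Conditions: TBSCl, imidazole, CH2Cl2, 0 °C to rt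
Reagents that add atoms: tert-butyldimethylsilyl chloride, CC(C)(C)[Si](C)(C)Cl
Why: Silylation of the primary alcohol; the α-stereocentre is not involved.

Step 14
Reactants: 24 methyl (2S)-3-[(tert-butyldimethylsilyl)oxy]-2-methylpropanoate
Product: 25 (2S)-3-[(tert-butyldimethylsilyl)oxy]-2-methylpropanoic acid
Conditions: LiOH·H2O, THF/MeOH/H2O, 0 °C to rt; then cold 1 M HCl to pH 3–4
Reagents that add atoms: lithium hydroxide, [Li+].[OH-]
Why: Mild saponification at 0 °C should cleave the methyl ester without β-elimination or epimerisation of the α-stereocentre.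

Step 15
Reactants: 22 (3aR,4S,6R,7R,7aR)-7-{3-[(tert-butyldimethylsilyl)oxy]prop-1-en-2-yl}-6-ethenyl-4-hydroxy-6-methyl-3-methylidenehexahydro-1-benzofuran-2(3H)-one; 25 (2S)-3-[(tert-butyldimethylsilyl)oxy]-2-methylpropanoic acid
Product: 26 (3aR,4S,6R,7R,7aR)-7-{3-[(tert-butyldimethylsilyl)oxy]prop-1-en-2-yl}-6-ethenyl-6-methyl-3-methylidene-2-oxooctahydro-1-benzofuran-4-yl (2S)-3-[(tert-butyldimethylsilyl)oxy]-2-methylpropanoate
Conditions: DCC (1.5 equiv), DMAP (0.2 equiv), CH2Cl2, 0 °C to rt
Reagents that add atoms: none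
Why: Steglich esterification (carbodiimide activation, DMAP acyl transfer) acylates the only free, equatorial secondary hydroxyl with retention at the carbinol and at the α-stereocentre of the acid.

Step 16
Reactants: 26 (3aR,4S,6R,7R,7aR)-7-{3-[(tert-butyldimethylsilyl)oxy]prop-1-en-2-yl}-6-ethenyl-6-methyl-3-methylidene-2-oxooctahydro-1-benzofuran-4-yl (2S)-3-[(tert-butyldimethylsilyl)oxy]-2-methylpropanoate
Product: 27 (3aR,4S,6R,7R,7aR)-6-ethenyl-7-(3-hydroxyprop-1-en-2-yl)-6-methyl-3-methylidene-2-oxooctahydro-1-benzofuran-4-yl (2S)-3-hydroxy-2-methylpropanoate (target)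
Conditions: HF·pyridine, THF/pyridine, 0 °C to rt
Reagents that add atoms: none
Why: Fluoride-mediated desilylation under buffered conditions should remove both primary TBS ethers without acyl migration, ester cleavage or conjugate addition to the α-methylene lactone.

**Compound list**

1 | (2S)-2-(chloromethyl)oxirane [(S)-epichlorohydrin] | ClC[C@@H]1CO1 | starting material
2 | isopropenylmagnesium bromide | CC(=C)[Mg]Br | starting material
3 | (2S)-1-chloro-4-methylpent-4-en-2-ol | ClC[C@@H](O)CC(C)=C | intermediate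
4 | (2S)-2-(2-methylprop-2-en-1-yl)oxirane | C=C(C)C[C@H]1CO1 | intermediate
5 | (4S)-6-methylhept-6-en-1-yn-4-ol | C#CC[C@@H](O)CC(C)=C | intermediate
6 | 1-methoxy-4-({[(4S)-6-methylhept-6-en-1-yn-4-yl]oxy}methyl)benzene | C#CC[C@@H](OCc1ccc(OC)cc1)CC(C)=C | intermediate
7 | 2-[(tert-butyldimethylsilyl)oxy]-N-methoxy-N-methylacetamide | CON(C)C(=O)CO[Si](C)(C)C(C)(C)C | starting material
8 | (6S)-1-[(tert-butyldimethylsilyl)oxy]-6-[(4-methoxyphenyl)methoxy]-8-methylnon-8-en-3-yn-2-one | CC(C)(C)[Si](C)(C)OCC(=O)C#CC[C@@H](OCc1ccc(OC)cc1)CC(C)=C | intermediate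
9 | (3Z,6S)-1-[(tert-butyldimethylsilyl)oxy]-4-iodo-6-[(4-methoxyphenyl)methoxy]-8-methylnona-3,8-dien-2-one | CC(C)(C)[Si](C)(C)OCC(=O)/C=C(\I)C[C@@H](OCc1ccc(OC)cc1)CC(C)=C | intermediate
10 | prop-2-en-1-ol (allyl alcohol) | C=CCO | starting material
11 | (3Z,6S)-1-[(tert-butyldimethylsilyl)oxy]-6-[(4-methoxyphenyl)methoxy]-8-methyl-4-(prop-2-en-1-yloxy)nona-3,8-dien-2-one | CC(C)(C)[Si](C)(C)OCC(=O)/C=C(\OCC=C)C[C@@H](OCc1ccc(OC)cc1)CC(C)=C | intermediate
12 | (2Z,4S,6Z)-2-{3-[(tert-butyldimethylsilyl)oxy]-2-oxopropylidene}-4-[(4-methoxyphenyl)methoxy]-6-methyl-3,4,5,8-tetrahydro-2H-oxocine | CC(C)(C)[Si](C)(C)OCC(=O)/C=C1\OC/C=C(C)\C[C@H](OCc2ccc(OC)cc2)C1 | intermediate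
13 | (2Z,4S,6Z)-2-(2-{[(tert-butyldimethylsilyl)oxy]methyl}prop-2-en-1-ylidene)-4-[(4-methoxyphenyl)methoxy]-6-methyl-3,4,5,8-tetrahydro-2H-oxocine | CC(C)(C)[Si](C)(C)OCC(=C)/C=C1\OC/C=C(C)\C[C@H](OCc2ccc(OC)cc2)C1 | intermediate
14 | (2R,3R,5S)-2-{3-[(tert-butyldimethylsilyl)oxy]prop-1-en-2-yl}-3-ethenyl-5-[(4-methoxyphenyl)methoxy]-3-methylcyclohexan-1-one | C=C[C@@]1(C)C[C@H](OCc2ccc(OC)cc2)CC(=O)[C@H]1C(=C)CO[Si](C)(C)C(C)(C)C | intermediate
15 | methyl bromoacetate | COC(=O)CBr | starting material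
16 | methyl 2-[(1R,3R,4R,6S)-3-{3-[(tert-butyldimethylsilyl)oxy]prop-1-en-2-yl}-4-ethenyl-6-[(4-methoxyphenyl)methoxy]-4-methyl-2-oxocyclohexyl]acetate | C=C[C@@]1(C)C[C@H](OCc2ccc(OC)cc2)[C@@H](CC(=O)OC)C(=O)[C@H]1C(=C)CO[Si](C)(C)C(C)(C)C | intermediate
17 | methyl 2-[(1S,2R,3R,4R,6S)-3-{3-[(tert-butyldimethylsilyl)oxy]prop-1-en-2-yl}-4-ethenyl-2-hydroxy-6-[(4-methoxyphenyl)methoxy]-4-methylcyclohexyl]acetate | C=C[C@@]1(C)C[C@H](OCc2ccc(OC)cc2)[C@@H](CC(=O)OC)[C@H](O)[C@H]1C(=C)CO[Si](C)(C)C(C)(C)C | intermediate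
18 | (3aR,4S,6R,7R,7aR)-7-{3-[(tert-butyldimethylsilyl)oxy]prop-1-en-2-yl}-6-ethenyl-4-[(4-methoxyphenyl)methoxy]-6-methylhexahydro-1-benzofuran-2(3H)-one | C=C[C@@]1(C)C[C@H](OCc2ccc(OC)cc2)[C@H]2CC(=O)O[C@@H]2[C@H]1C(=C)CO[Si](C)(C)C(C)(C)C | intermediate
19 | (3aR,4S,6R,7R,7aR)-7-{3-[(tert-butyldimethylsilyl)oxy]prop-1-en-2-yl}-3-[(dimethylamino)methyl]-6-ethenyl-4-[(4-methoxyphenyl)methoxy]-6-methylhexahydro-1-benzofuran-2(3H)-one (C3 epimers, inconsequential) | C=C[C@@]1(C)C[C@H](OCc2ccc(OC)cc2)[C@H]2C(CN(C)C)C(=O)O[C@@H]2[C@H]1C(=C)CO[Si](C)(C)C(C)(C)C | intermediate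
20 | {[(3aR,4S,6R,7R,7aR)-7-{3-[(tert-butyldimethylsilyl)oxy]prop-1-en-2-yl}-6-ethenyl-4-[(4-methoxyphenyl)methoxy]-6-methyl-2-oxooctahydro-1-benzofuran-3-yl]methyl}trimethylammonium iodide (C3 epimers) | C=C[C@@]1(C)C[C@H](OCc2ccc(OC)cc2)[C@H]2C(C[N+](C)(C)C)C(=O)O[C@@H]2[C@H]1C(=C)CO[Si](C)(C)C(C)(C)C.[I-] | intermediate
21 | (3aR,4S,6R,7R,7aR)-7-{3-[(tert-butyldimethylsilyl)oxy]prop-1-en-2-yl}-6-ethenyl-4-[(4-methoxyphenyl)methoxy]-6-methyl-3-methylidenehexahydro-1-benzofuran-2(3H)-one | C=C[C@@]1(C)C[C@H](OCc2ccc(OC)cc2)[C@H]2C(=C)C(=O)O[C@@H]2[C@H]1C(=C)CO[Si](C)(C)C(C)(C)C | intermediate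
22 | (3aR,4S,6R,7R,7aR)-7-{3-[(tert-butyldimethylsilyl)oxy]prop-1-en-2-yl}-6-ethenyl-4-hydroxy-6-methyl-3-methylidenehexahydro-1-benzofuran-2(3H)-one | C=C[C@@]1(C)C[C@H](O)[C@H]2C(=C)C(=O)O[C@@H]2[C@H]1C(=C)CO[Si](C)(C)C(C)(C)C | intermediate
23 | methyl (2S)-3-hydroxy-2-methylpropanoate [(S)-Roche ester] | COC(=O)[C@@H](C)CO | starting material
24 | methyl (2S)-3-[(tert-butyldimethylsilyl)oxy]-2-methylpropanoate | COC(=O)[C@@H](C)CO[Si](C)(C)C(C)(C)C | intermediate
25 | (2S)-3-[(tert-butyldimethylsilyl)oxy]-2-methylpropanoic acid | OC(=O)[C@@H](C)CO[Si](C)(C)C(C)(C)C | intermediate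
26 | (3aR,4S,6R,7R,7aR)-7-{3-[(tert-butyldimethylsilyl)oxy]prop-1-en-2-yl}-6-ethenyl-6-methyl-3-methylidene-2-oxooctahydro-1-benzofuran-4-yl (2S)-3-[(tert-butyldimethylsilyl)oxy]-2-methylpropanoate | C=C[C@@]1(C)C[C@H](OC(=O)[C@@H](C)CO[Si](C)(C)C(C)(C)C)[C@H]2C(=C)C(=O)O[C@@H]2[C@H]1C(=C)CO[Si](C)(C)C(C)(C)C | intermediate
27 | (3aR,4S,6R,7R,7aR)-6-ethenyl-7-(3-hydroxyprop-1-en-2-yl)-6-methyl-3-methylidene-2-oxooctahydro-1-benzofuran-4-yl (2S)-3-hydroxy-2-methylpropanoate | C=C[C@@]1(C)C[C@H](OC(=O)[C@@H](C)CO)[C@H]2C(=C)C(=O)O[C@@H]2[C@H]1C(=C)CO | target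

**Step count and risks**

Total steps: 16. Longest linear sequence: 14 (steps 1–12, 15, 16).

Steps most likely to fail:

1. Step 8 (methylenation and ring contraction). What may go wrong: the ring contraction sets in while the titanium methylidene is still present, so that the new C7a ketone is methylenated as well; the α-silyloxy vinylogous ketone is enolised instead of methylenated; or the acid-labile 2-alkoxydiene hydrolyses before it rearranges. Fallback: from oxocine 12 the methylene is brought in by a Peterson olefination and not by a titanium carbenoid. Me3SiCH2Li/CeCl3 (THF, −78 °C) should add 1,2 to the carbonyl to give the β-hydroxysilane F1, and KH (THF, 0 °C) should then eliminate it to dienyl ether 13 under strictly basic, carbenoid-free conditions. Dienyl ether 13 is heated in base-washed glass (toluene, 120 °C) and the route is rejoined at ketone 14.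

2. Step 7 (ring-closing metathesis). What may go wrong: intermolecular metathesis of the reactive allyl ether (oligomerisation) outruns closure onto the sluggish 1,1-disubstituted olefin. Fallback: the ring-closing bond is changed from C=C to C–O. From iodo enone 9, cross-metathesis with (Z)-but-2-ene-1,4-diol (second-generation Grubbs catalyst, CH2Cl2, 40 °C) should give the trisubstituted allylic alcohol as the (8Z)-isomer F2 together with the (8E)-isomer F3. The (8E)-isomer F3 cannot cyclise and is returned to the mixture by sensitised photoisomerisation. The (8Z)-isomer F2 is closed by intramolecular copper-catalysed O-vinylation (CuI, 3,4,7,8-tetramethyl-1,10-phenanthroline, Cs2CO3, toluene, high dilution), and the route is rejoined at oxocine 12.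

3. Step 9 (regioselective alkylation). What may go wrong: the base removes the doubly activated C7 methine proton (α to the ketone and allylic) in place of a C3a proton, which leads to epimerisation or alkylation at C7, or the C3a enolate expels the β-OPMB group. Fallback: the regiochemistry is fixed through an aza-enolate. From ketone 14, condensation with 1,1-dimethylhydrazine (EtOH, AcOH cat., 60 °C) should give the N,N-dimethylhydrazone F4. Its metalation with LiN(iPr)2 (THF, −78 to 0 °C) occurs at the less substituted α-CH2, and alkylation with 15 should give the alkylated hydrazone F5. Mild hydrolysis (aqueous oxalic acid/Et2O) rejoins the route at keto ester 16.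

Further compounds
F1 | step 8 | (2Z,4S,6Z)-2-{3-[(tert-butyldimethylsilyl)oxy]-2-hydroxy-2-[(trimethylsilyl)methyl]propylidene}-4-[(4-methoxyphenyl)methoxy]-6-methyl-3,4,5,8-tetrahydro-2H-oxocine (both carbinol epimers, inconsequential) | CC(C)(C)[Si](C)(C)OCC(O)(C[Si](C)(C)C)/C=C1\OC/C=C(C)\C[C@H](OCc2ccc(OC)cc2)C1
F2 | step 7 | (3Z,6S,8Z)-1-[(tert-butyldimethylsilyl)oxy]-10-hydroxy-4-iodo-6-[(4-methoxyphenyl)methoxy]-8-methyldeca-3,8-dien-2-one | CC(C)(C)[Si](C)(C)OCC(=O)/C=C(\I)C[C@@H](OCc1ccc(OC)cc1)C/C(C)=C\CO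
F3 | step 7 | (3Z,6S,8E)-1-[(tert-butyldimethylsilyl)oxy]-10-hydroxy-4-iodo-6-[(4-methoxyphenyl)methoxy]-8-methyldeca-3,8-dien-2-one | CC(C)(C)[Si](C)(C)OCC(=O)/C=C(\I)C[C@@H](OCc1ccc(OC)cc1)C/C(C)=C/CO
F4 | step 9 | N,N-dimethylhydrazone of ketone 14: 2-[(2R,3R,5S)-2-{3-[(tert-butyldimethylsilyl)oxy]prop-1-en-2-yl}-3-ethenyl-5-[(4-methoxyphenyl)methoxy]-3-methylcyclohexylidene]-1,1-dimethylhydrazine | C=C[C@@]1(C)C[C@H](OCc2ccc(OC)cc2)CC(=NN(C)C)[C@H]1C(=C)CO[Si](C)(C)C(C)(C)C
F5 | step 9 | N,N-dimethylhydrazone of keto ester 16: methyl 2-[(1S,3R,4R,6S)-3-{3-[(tert-butyldimethylsilyl)oxy]prop-1-en-2-yl}-2-(2,2-dimethylhydrazinylidene)-4-ethenyl-6-[(4-methoxyphenyl)methoxy]-4-methylcyclohexyl]acetate | C=C[C@@]1(C)C[C@H](OCc2ccc(OC)cc2)[C@@H](CC(=O)OC)C(=NN(C)C)[C@H]1C(=C)CO[Si](C)(C)C(C)(C)C
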